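**Remarks on the chemistry**

- Ring positions are written a1–a6 for ring A (a1 propanoyl carbon, a2/a4/a6 C–OH, a3 C–Me, a5 bridge carbon) and b1–b6 for ring B (b1 bridge carbon, b2 C–OH, b3 propanoyl carbon, b4 C–OH, b5 C–Me, b6 C–OMe). A capital A followed by a number denotes a compound of an alternative.
- Structure check: tracing the atoms of 13 through 16 and 17 into ring B reproduces the b2-OH / b3-acyl / b4-OH / b5-Me / b6-OMe pattern of the target, so no structural correction is needed. The refinement made on the way to 13 is an N-isopropyl carbamate as directing group, which is removed by amine base in the same pot as the triflation.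
- Assumption: compounds 1, 14 and 18 are purchased.

## Structural features

The target is a diarylmethane in which two hexasubstituted benzene rings, ring A and ring B, are joined only through one CH2 group. It has no stereocenter, no further ring, and no side chains other than two propanoyl groups. Ring A is a 2,4,6-trihydroxy-3-methylpropiophenone unit with all three oxygens free, so it derives from a symmetric phloroglucinol. Ring B has the same carbon pattern, but its oxygens differ: b2 and b4 are free hydroxyls flanking the ketone at b3, and b6 is a methyl ether between the bridge carbon b1 and the methyl-bearing b5. The free acylphloroglucinol units are easily oxidised and C-alkylated, and the bis(2-hydroxyaryl)methane bridge can be cleaved and redistributed through quinone-methide equilibria under base or heat, so the bridge is best formed last and gently. The real difficulty is ring B: in a monomethyl ether of 2-methylphloroglucinol the two open carbons (future b1 and b3) are each flanked by two oxygens, so an electrophilic acylation cannot be trusted to choose b3. The key step exploits the adjacency of b3 (C-acyl) and b4 (C–OH): both the b3–C(=O) and b4–O bonds are made at once by inserting the b3≡b4 aryne into the C–O bond of propanoic acid, with the b2 oxygen, held as a benzyl ether, deciding which aryne carbon receives oxygen.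

## Logic of the disconnections

**22 to 20 and 17.** The cut is the bond between the bridge methylene and b1. It is made last because this is the most labile C–C bond of 22 and because both halves are then finished rings that never need to be told apart again. The methylene stays on ring A as the aminomethyl group of 20, which unmasks the electrophile 21 on warming. 17 has a single unsubstituted ring carbon, so the site of attack is not in question. The forward step must make the crossed product faster than 21 is consumed by ipso attack on 20, and must stay mild enough that the bridge of 22 is not redistributed.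

**20 to 19, and 19 to 18 and 14.** The a5–CH2 bond and then the a1–acyl bond are cut. Ring A is symmetric in its oxygens, so two C–C disconnections lead to 18, whose two open ring carbons are equivalent. The first acylation defines a1 and leaves a5 as the only site for aminomethylation. The demand is mono-acylation of 18 and mono-aminomethylation of 19 without methylene bridging of two molecules of 19.

**17 to 16.** Only the benzyl–oxygen bond at b2 is cut. The benzyl group serves twice upstream: as the inductive director of the key step and as the label that keeps the b2 oxygen distinct from the b6 methyl ether. Its removal must spare the aryl ketone and the methyl ether, which neutral hydrogenolysis should do.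

**16 to 13 and 14, through 15.** The b3–C(=O) and b4–O bonds are cut together. The propanoyl group then comes from 14 in one operation, and its place between b2 and b4 is set by the polarity of 15 and not by a competition between b1 and b3. All of ring B is reduced to a silyl triflate of a simple trioxygenated toluene. The demand is that oxygen adds at b4 and that the resulting aryl anion is acylated before it is protonated.

**13 to 11 (through 12), 11 to 7 (through 8, 9 and 10), 7 to 6.** The O–S bond, the C–Si bond at b3 and the carbamate C–O bond are cut. The phenol oxygen of 6 becomes the b4 oxygen, and the only C–H ortho to it, which is also ortho to the benzyloxy group, is the future b3. A carbamate-directed metalation therefore puts silicon exactly where the aryne needs it. The demand is that ring lithiation outpaces deprotonation at the benzylic ether carbon and at the ring methyl, and that the carbamate is cleaved without loss of the C–Si bond.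

**6 to 3 (through 4 and 5), 3 to 2, 2 to 1.** The ring methyl is traced back to a formyl group and the two ether O–C bonds are cut. The formyl group of 1 differentiates the three hydroxyls: the para one is benzylated first, one ortho one is methylated second, and the last ortho hydroxyl, held by hydrogen bonding, is kept and later carries the carbamate. The demand is a site-selective mono-benzylation and a formyl-to-methyl reduction that spares the benzyl ether.

## Other disconnections considered

**Alternative 1:** The cut is the a1–a6 bond of ring A. In the forward direction Mg(OMe)2 in methanol would fold an open-chain triketo ester by a Claisen (Dieckmann-type) condensation, closing ring A of 1-[2,4,6-trihydroxy-3-methyl-5-[(2,4,6-trimethoxy-3-methylphenyl)methyl]phenyl]propan-1-one A1 from methyl 4-methyl-3,5,7-trioxo-2-[(2,4,6-trimethoxy-3-methylphenyl)methyl]nonanoate A2.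
- In its favour: the folding mirrors polyketide biosynthesis; every substituent of ring A is placed by the chain sequence; ring A needs no protecting groups.
- Where it is better than the chosen plan: the bridge is an ordinary C–C bond made early by enolate alkylation, so there is no late phenol–phenol coupling and no risk of bridge redistribution.
- Where it is equal: in A1 the only open position of ring B is b3, so a later acylation would be as unambiguous as the aryne insertion.
- Against it here:
  - A2 has five acidic sites and would take many steps to assemble.
  - Aldol closure to a resorcylate and O-cyclisation to pyrones compete with the Claisen mode, and only magnesium chelation holds them back.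
  - It builds de novo the ring that is available in one step from 18.
  - A1 still lacks the ring B ketone and carries three methyl ethers, of which exactly two (b2, b4) must be cleaved. That would rest on chelation-controlled dealkylation (for example BCl3) after an acylation that the free ring A phenols would complicate.
- Comparison: mechanistically both plans rely on an intramolecular acyl transfer to carbon, but the chosen plan applies it to the difficult ring. In step economy Alternative 1 is clearly longer.

**Alternative 2:** The cuts are the b1–b2 and b5–b6 bonds, with b2–b3 formed in the same cascade. Heating 3-ethoxy-2-methylcyclobut-2-en-1-one A4 with the ynol ether 1,3,5-tris(benzyloxy)-2-(3-methoxyprop-2-yn-1-yl)-4-methylbenzene A5 would give 5-ethoxy-3-methoxy-4-methyl-2-[[2,4,6-tris(benzyloxy)-3-methylphenyl]methyl]phenol A3. The Danheiser benzannulation runs by four-electron ring opening to a vinylketene, [2+2] cycloaddition, a second ring opening and six-electron electrocyclisation.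
- In its favour: the substitution pattern of ring B is enforced by the connectivity of a reagent-free pericyclic cascade.
- Where it is better than the chosen plan: regiocontrol is structural, whereas the aryne step rests on an electronic bias. The bridge is in place before ring B exists. A3 has exactly one open C–H on each ring (a1 and b3), so both propanoyl groups could be introduced in one double Friedel–Crafts acylation with no regiochemical choice.
- Against it here:
  - A4 needs ketene-type cycloaddition chemistry with volatile, hazardous partners.
  - A5 is an acid- and heat-sensitive ynol ether that takes several steps from a ring A precursor.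
  - The benzyl ethers of A3 are exposed to Lewis acid in the acylation.
  - The b4 ethyl ether must be cleaved while the b6 methyl ether stays, which again relies on chelation to the new ketone.
- Comparison: the step count is estimated as equal to or somewhat longer than the chosen route, with less robust intermediates.

**Alternative 3:** The cuts are the a1–a2 and a5–a6 bonds. The diene 2-(tert-butyldimethylsilyloxy)-4-methoxy-3-methyl-1-[(2,4,6-trimethoxy-3-methylphenyl)methyl]cyclohexa-1,3-diene A7, derived from 2-methylcyclohexane-1,3-dione A9, would add 1-ethoxypent-1-yn-3-one A8. The bicyclic adduct would then lose ethylene (Alder–Rickert) to give 1-[2-ethoxy-4-hydroxy-6-methoxy-5-methyl-3-[(2,4,6-trimethoxy-3-methylphenyl)methyl]phenyl]propan-1-one A6.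
- In its favour: the ring A ketone is built in; the regiochemistry follows from matching the nucleophilic diene terminus with the electrophilic alkyne carbon; aromatisation is irreversible; the starting dione is cheap.
- Where it is equal or better: the pericyclic regiocontrol is in principle as dependable as the aryne polarity, and the bridge is made early by enolate alkylation, which avoids the late coupling.
- Against it here:
  - Both diene termini are fully substituted and the alkyne is disubstituted, so the cycloaddition creates two quaternary bridgeheads.
  - The dienophile is deactivated by its donor group, which would call for forcing temperatures at which a silyl dienol ether and an ynone may not last.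
  - The effort goes into ring A, which the chosen plan obtains in one step from 18.
  - A6 still needs two ortho ethers removed on ring A, and on ring B the same acylation and selective demethylation as in Alternative 1.
- Comparison: in step economy it is clearly the longest of the plans.

Key step: step 7

## Route

Step 1
Reactants: 1 2,4,6-trihydroxybenzaldehyde
Product: 2 4-(benzyloxy)-2,6-dihydroxybenzaldehyde
Conditions: BnBr (1.0 equiv), CsHCO3 (1.1 equiv), MeCN, 60 °C
Reagents that add atoms: benzyl bromide, BrCc1ccccc1
Why: Williamson ether synthesis under weak-base control; the 4-OH, para to the formyl group, is the most acidic and least hindered hydroxyl, so one equivalent of halide with a hydrogencarbonate base should alkylate it in preference to the two ortho hydroxyls.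

Step 2
Reactants: 2 4-(benzyloxy)-2,6-dihydroxybenzaldehyde
Product: 3 4-(benzyloxy)-2-hydroxy-6-methoxybenzaldehyde
Conditions: MeI (1.1 equiv), K2CO3 (1.1 equiv), acetone, rt
Reagents that add atoms: iodomethane, CI
Why: Williamson O-methylation; the two ortho hydroxyls of 2 are equivalent, and once one is methylated the other is locked in a strong hydrogen bond to the formyl oxygen and should resist a second alkylation.

Step 3
Reactants: 3 4-(benzyloxy)-2-hydroxy-6-methoxybenzaldehyde
Product: 6 5-(benzyloxy)-3-methoxy-2-methylphenol, via aryl tert-butyl carbonate 4 (not isolated), via ortho-quinone methide 5 (not isolated)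
Conditions: Boc2O, DMAP (cat.), THF, 0 °C → rt; then NaBH4, H2O, 0 °C → rt
Reagents that add atoms: none
Why: Carbonate-assisted reductive deoxygenation of a salicylaldehyde; hydride reduces the formyl group, the carbonate migrates to the benzylic oxygen and is expelled by the phenoxide to give 5, and a second hydride adds to 5 to give the ortho-methylphenol. Benzyl and methyl ethers are inert to NaBH4, and neither cyanide nor hydrogenation is needed.

Step 4
Reactants: 6 5-(benzyloxy)-3-methoxy-2-methylphenol
Product: 7 5-(benzyloxy)-3-methoxy-2-methylphenyl N-(propan-2-yl)carbamate
Conditions: i-PrNCO (1.5 equiv), Et3N (cat.), CH2Cl2, rt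
Reagents that add atoms: isopropyl isocyanate, CC(C)N=C=O
Why: Base-catalysed addition of the phenol to the isocyanate; the secondary carbamate is a strong directing group for ortho-metalation and is later removable with amine base.

Step 5
Reactants: 7 5-(benzyloxy)-3-methoxy-2-methylphenyl N-(propan-2-yl)carbamate
Product: 11 3-(benzyloxy)-5-methoxy-6-methyl-2-(trimethylsilyl)phenyl N-(propan-2-yl)carbamate, via N-silyl carbamate 8 (not isolated), via aryllithium 9 (not isolated), via bis-silyl carbamate 10 (not isolated)
Conditions: TBSOTf, TMEDA, Et2O, 0 °C → rt; n-BuLi, TMEDA, −78 °C; TMSCl, −78 °C → rt; aq. NaHSO4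
Reagents that add atoms: chlorotrimethylsilane, C[Si](C)(C)Cl
Why: Directed ortho-metalation; in situ N-silylation masks the N–H and blocks anionic Fries migration, n-BuLi/TMEDA then lithiates the only ring C–H ortho to the carbamate, which is also ortho to the benzyloxy group, and TMSCl silylates that carbon. The N-silyl group is lost in the acidic work-up.

Step 6
Reactants: 11 3-(benzyloxy)-5-methoxy-6-methyl-2-(trimethylsilyl)phenyl N-(propan-2-yl)carbamate
Product: 13 3-(benzyloxy)-5-methoxy-6-methyl-2-(trimethylsilyl)phenyl trifluoromethanesulfonate, via silylphenol 12 (not isolated)
Conditions: DBU, Et2NH, MeCN, 40 °C; then PhNTf2, rt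
Reagents that add atoms: N-phenylbis(trifluoromethanesulfonimide), O=S(=O)(N(c1ccccc1)S(=O)(=O)C(F)(F)F)C(F)(F)F
Why: DBU-promoted E1cB cleavage of the N–H carbamate releases the phenoxide while Et2NH scavenges the isocyanate, and the phenoxide is triflated in the same pot; this is the standard access to ortho-silylaryl triflates and avoids Tf2O. The phenoxide is flanked by silyl and methyl groups, so gentle warming may be needed.

Step 7
Reactants: 13 3-(benzyloxy)-5-methoxy-6-methyl-2-(trimethylsilyl)phenyl trifluoromethanesulfonate; 14 propanoic acid
Product: 16 1-[6-(benzyloxy)-2-hydroxy-4-methoxy-3-methylphenyl]propan-1-one, via aryne 15 (not isolated)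
Conditions: CsF (4 equiv), anhydrous THF, 125 °C, sealed tube; 14 held at about 1.0 equiv
Reagents that add atoms: none
Why: Fluoride attacks silicon of 13 and the resulting aryl anion expels triflate to give aryne 15 (b3≡b4), while CsF converts 14 into cesium propanoate. The carboxylate oxygen adds to b4, the aryne carbon remote from the benzyloxy group, because the inductively withdrawing oxygen on b2 distorts the aryne so that b4 is the more electrophilic terminus and the developing negative charge at b3 is stabilised next to the C–O bond. The aryl anion at b3 then attacks the carbonyl of the newly formed aryl ester (4-exo-trig), and the strained four-membered alkoxide opens by C–O cleavage to the phenoxide of 16, a net 1,3 O-to-C acyl shift of the anionic Fries type. The closest known reaction type is the CsF-mediated insertion of arynes into the C–O bond of carboxylic acids, which gives ortho-hydroxyaryl ketones. No ring persists in the product, since the four-membered ring is transient, and no stereocenter is formed. Two selectivities are needed: the regiochemistry of oxygen addition, secured by the b2 benzyloxy group (the b5 methyl and the b2 ether hinder the two termini to a similar degree, so the electronic bias decides), and C-acylation in preference to protonation of the aryl anion, favoured by keeping 14 near one equivalent, excluding water, and running hot so that intramolecular acyl transfer outruns proton transfer. The product phenoxide is chelated to the ketone and flanked by the b5 methyl, which should slow its arylation by a second aryne.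

Step 8
Reactants: 16 1-[6-(benzyloxy)-2-hydroxy-4-methoxy-3-methylphenyl]propan-1-one
Product: 17 1-(2,6-dihydroxy-4-methoxy-3-methylphenyl)propan-1-one
Conditions: H2 (1 atm), 10% Pd/C, EtOAc, rt
Reagents that add atoms: none
Why: Catalytic hydrogenolysis of the benzyl aryl ether; the doubly ortho-substituted, hydrogen-bonded aryl ketone and the methyl ether should not be reduced at balloon pressure and room temperature.

Step 9
Reactants: 18 2-methylphloroglucinol (2-methylbenzene-1,3,5-triol); 14 propanoic acid
Product: 19 1-(2,4,6-trihydroxy-3-methylphenyl)propan-1-one
Conditions: BF3·OEt2, 80 °C; then aq. NaOAc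
Reagents that add atoms: none
Why: Friedel–Crafts C-acylation of a phloroglucinol by a carboxylic acid under BF3 activation (O-acylation and Fries-type migration may intervene); the two open ring positions of 18 are equivalent, and the first acyl group deactivates the ring towards a second acylation.

Step 10
Reactants: 19 1-(2,4,6-trihydroxy-3-methylphenyl)propan-1-one
Product: 20 1-{3-[(dimethylamino)methyl]-2,4,6-trihydroxy-5-methylphenyl}propan-1-one
Conditions: CH2=NMe2+ I− (1.05 equiv), Et3N (1.0 equiv), MeCN, 0 °C → rt
Reagents that add atoms: N,N-dimethylmethyleneiminium iodide, C=[N+](C)C.[I-]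
Why: Mannich reaction with a preformed iminium salt; 19 has a single unsubstituted ring carbon, flanked by two hydroxyls, so aminomethylation is regiochemically unambiguous. The preformed salt avoids free formaldehyde, which would bridge two molecules of 19.

Step 11
Reactants: 20 1-{3-[(dimethylamino)methyl]-2,4,6-trihydroxy-5-methylphenyl}propan-1-one; 17 1-(2,6-dihydroxy-4-methoxy-3-methylphenyl)propan-1-one
Product: 22 1-{3-[(2,4-dihydroxy-6-methoxy-5-methyl-3-propanoylphenyl)methyl]-2,4,6-trihydroxy-5-methylphenyl}propan-1-one, via ortho-quinone methide 21 (not isolated)
Conditions: 20 (1.3 equiv), MeCN, 80 °C, N2 sweep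
Reagents that add atoms: none
Why: Thermal loss of Me2NH from the zwitterionic Mannich base gives ortho-quinone methide 21, which is trapped in a Michael-type C-alkylation by the only open ring carbon of 17, para to one hydroxyl and ortho to the other. Rearomatisation of both rings drives the reaction, and sweeping out the amine limits base-induced exchange of the bridge.

## Compound list

1 | 2,4,6-trihydroxybenzaldehyde | O=Cc1c(O)cc(O)cc1O | starting material
2 | 4-(benzyloxy)-2,6-dihydroxybenzaldehyde | O=Cc1c(O)cc(OCc2ccccc2)cc1O | intermediate
3 | 4-(benzyloxy)-2-hydroxy-6-methoxybenzaldehyde | COc1cc(OCc2ccccc2)cc(O)c1C=O | intermediate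
4 | 5-(benzyloxy)-2-formyl-3-methoxyphenyl tert-butyl carbonate | CC(C)(C)OC(=O)Oc1cc(OCc2ccccc2)cc(OC)c1C=O | intermediate
5 | 3-(benzyloxy)-5-methoxy-6-methylidenecyclohexa-2,4-dien-1-one | C=C1C(=O)C=C(OCc2ccccc2)C=C1OC | intermediate
6 | 5-(benzyloxy)-3-methoxy-2-methylphenol | COc1cc(OCc2ccccc2)cc(O)c1C | intermediate
7 | 5-(benzyloxy)-3-methoxy-2-methylphenyl N-(propan-2-yl)carbamate | COc1cc(OCc2ccccc2)cc(OC(=O)NC(C)C)c1C | intermediate
8 | 5-(benzyloxy)-3-methoxy-2-methylphenyl N-(tert-butyldimethylsilyl)-N-(propan-2-yl)carbamate | COc1cc(OCc2ccccc2)cc(OC(=O)N(C(C)C)[Si](C)(C)C(C)(C)C)c1C | intermediate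
9 | [2-(benzyloxy)-6-{[N-(tert-butyldimethylsilyl)-N-(propan-2-yl)carbamoyl]oxy}-4-methoxy-5-methylphenyl]lithium | COc1cc(OCc2ccccc2)c([Li])c(OC(=O)N(C(C)C)[Si](C)(C)C(C)(C)C)c1C | intermediate
10 | 3-(benzyloxy)-5-methoxy-6-methyl-2-(trimethylsilyl)phenyl N-(tert-butyldimethylsilyl)-N-(propan-2-yl)carbamate | COc1cc(OCc2ccccc2)c([Si](C)(C)C)c(OC(=O)N(C(C)C)[Si](C)(C)C(C)(C)C)c1C | intermediate
11 | 3-(benzyloxy)-5-methoxy-6-methyl-2-(trimethylsilyl)phenyl N-(propan-2-yl)carbamate | COc1cc(OCc2ccccc2)c([Si](C)(C)C)c(OC(=O)NC(C)C)c1C | intermediate
12 | 3-(benzyloxy)-5-methoxy-6-methyl-2-(trimethylsilyl)phenol | COc1cc(OCc2ccccc2)c([Si](C)(C)C)c(O)c1C | intermediate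
13 | 3-(benzyloxy)-5-methoxy-6-methyl-2-(trimethylsilyl)phenyl trifluoromethanesulfonate | COc1cc(OCc2ccccc2)c([Si](C)(C)C)c(OS(=O)(=O)C(F)(F)F)c1C | intermediate
14 | propanoic acid | CCC(=O)O | starting material
15 | 3-(benzyloxy)-5-methoxy-6-methyl-1,2-didehydrobenzene (aryne) | COC1=C(C)C#CC(OCc2ccccc2)=C1 | intermediate
16 | 1-[6-(benzyloxy)-2-hydroxy-4-methoxy-3-methylphenyl]propan-1-one | CCC(=O)c1c(O)c(C)c(OC)cc1OCc1ccccc1 | intermediate
17 | 1-(2,6-dihydroxy-4-methoxy-3-methylphenyl)propan-1-one | CCC(=O)c1c(O)c(C)c(OC)cc1O | intermediate
18 | 2-methylphloroglucinol (2-methylbenzene-1,3,5-triol) | Cc1c(O)cc(O)cc1O | starting material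
19 | 1-(2,4,6-trihydroxy-3-methylphenyl)propan-1-one | CCC(=O)c1c(O)c(C)c(O)cc1O | intermediate
20 | 1-{3-[(dimethylamino)methyl]-2,4,6-trihydroxy-5-methylphenyl}propan-1-one | CCC(=O)c1c(O)c(C)c(O)c(CN(C)C)c1O | intermediate
21 | 3,5-dihydroxy-2-methyl-6-methylidene-4-propanoylcyclohexa-2,4-dien-1-one | C=C1C(=O)C(C)=C(O)C(C(=O)CC)=C1O | intermediate
22 | 1-{3-[(2,4-dihydroxy-6-methoxy-5-methyl-3-propanoylphenyl)methyl]-2,4,6-trihydroxy-5-methylphenyl}propan-1-one | CCC(=O)c1c(O)c(C)c(O)c(Cc2c(O)c(C(=O)CC)c(O)c(C)c2OC)c1O | target

## Step count and least certain steps

Total: 11 steps. Longest linear sequence: 9 steps (steps 1–8 and 11); the ring A branch (steps 9 and 10) joins at step 11.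

**Key step 7.** Three processes may spoil it:
- protonation of the b3 aryl anion by the acid or by bifluoride before the acyl shift, which stops the sequence at the O-aryl ester stage;
- erosion of regiocontrol in the carboxylate addition if the b5 methyl weighs more than expected against the b2 ether;
- further arylation of the product phenoxide by a second aryne.

The fallback keeps the same regiochemical handle but drops the aryne. It sets out from 7: the aryllithium 9 is generated exactly as in step 5 (through 8) and is acylated at −78 °C with N-methoxy-N-methylpropanamide, giving after acidic work-up 3-(benzyloxy)-5-methoxy-6-methyl-2-propanoylphenyl N-(propan-2-yl)carbamate F1. Treatment of this carbamate with DBU and Et2NH in MeCN at 40 °C then releases the phenol and rejoins the route at 16. Both operations are established directed-metalation and carbamate-cleavage chemistry.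

**Step 5.** The base may deprotonate the benzylic CH2 of the ether (followed by Wittig rearrangement) or the ring methyl instead of the ring C–H, and incomplete N-silylation would allow anionic Fries migration of the carbamoyl group. The fallback replaces deprotonation by halogen–metal exchange, which is far faster than any of these deprotonations. It sets out from 6. An amine-catalysed ortho-bromination (NBS, cat. i-Pr2NH, CH2Cl2, 0 °C) should give 3-(benzyloxy)-2-bromo-5-methoxy-6-methylphenol F2. Silylation of the hydroxyl with hexamethyldisilazane gives [3-(benzyloxy)-2-bromo-5-methoxy-6-methylphenoxy]trimethylsilane F3. Treatment with n-BuLi in THF at −78 °C triggers bromine–lithium exchange and a retro-Brook O-to-C silyl shift, and the resulting phenoxide is triflated in the same flask with PhNTf2, rejoining the route at 13. The weak point of this detour is the site selectivity of the bromination, ortho against para to the hydroxyl.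

**Step 11.** Quinone methide 21 may be consumed by ipso attack on 20 with loss of the aminomethyl group (self-coupling of ring A). The liberated amine may promote redistribution of the methylene bridge in the product. Loss of amine may also be sluggish at 80 °C. The fallback exchanges the roles of the two rings so that the cheap partner can be used in large excess. It sets out from 17, which is aminomethylated with N,N-dimethylmethyleneiminium iodide and Et3N to 1-{3-[(dimethylamino)methyl]-2,6-dihydroxy-4-methoxy-5-methylphenyl}propan-1-one F4. This Mannich base is then heated in MeCN with three equivalents of 19, whose single open ring carbon traps the ring B quinone methide, arriving directly at 22.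

**Step 1.** Site selectivity of the mono-benzylation may be poor, through over-alkylation, alkylation of an ortho hydroxyl, or C-benzylation of the electron-rich ring. The fallback replaces selective alkylation by exhaustive protection and chelation-controlled deprotection. It sets out from 1. Two equivalents of BnBr with K2CO3 in DMF give 2,4-bis(benzyloxy)-6-hydroxybenzaldehyde F5, since the last, hydrogen-bonded hydroxyl resists alkylation. Methylation of that hydroxyl (MeI, K2CO3, DMF) gives 2,4-bis(benzyloxy)-6-methoxybenzaldehyde F6. MgBr2·OEt2 in toluene/Et2O at reflux should then remove only the benzyl group ortho to the formyl group, rejoining the route at 3.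

## Further compounds

F1 | step 7 | 3-(benzyloxy)-5-methoxy-6-methyl-2-propanoylphenyl N-(propan-2-yl)carbamate | CCC(=O)c1c(OC(=O)NC(C)C)c(C)c(OC)cc1OCc1ccccc1
F2 | step 5 | 3-(benzyloxy)-2-bromo-5-methoxy-6-methylphenol | COc1cc(OCc2ccccc2)c(Br)c(O)c1C
F3 | step 5 | [3-(benzyloxy)-2-bromo-5-methoxy-6-methylphenoxy]trimethylsilane | COc1cc(OCc2ccccc2)c(Br)c(O[Si](C)(C)C)c1C
F4 | step 11 | 1-{3-[(dimethylamino)methyl]-2,6-dihydroxy-4-methoxy-5-methylphenyl}propan-1-one | CCC(=O)c1c(O)c(C)c(OC)c(CN(C)C)c1O
F5 | step 1 | 2,4-bis(benzyloxy)-6-hydroxybenzaldehyde | O=Cc1c(O)cc(OCc2ccccc2)cc1OCc1ccccc1
F6 | step 1 | 2,4-bis(benzyloxy)-6-methoxybenzaldehyde | COc1cc(OCc2ccccc2)cc(OCc2ccccc2)c1C=O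
A1 | alternative 1 | 1-[2,4,6-trihydroxy-3-methyl-5-[(2,4,6-trimethoxy-3-methylphenyl)methyl]phenyl]propan-1-one | CCC(=O)c1c(O)c(C)c(O)c(Cc2c(OC)cc(OC)c(C)c2OC)c1O
A2 | alternative 1 | methyl 4-methyl-3,5,7-trioxo-2-[(2,4,6-trimethoxy-3-methylphenyl)methyl]nonanoate | CCC(=O)CC(=O)C(C)C(=O)C(Cc1c(OC)cc(OC)c(C)c1OC)C(=O)OC
A3 | alternative 2 | 5-ethoxy-3-methoxy-4-methyl-2-[[2,4,6-tris(benzyloxy)-3-methylphenyl]methyl]phenol | COc1c(C)c(OCC)cc(O)c1Cc1c(OCc2ccccc2)cc(OCc2ccccc2)c(C)c1OCc1ccccc1
A4 | alternative 2 | 3-ethoxy-2-methylcyclobut-2-en-1-one | CCOC1=C(C)C(=O)C1
A5 | alternative 2 | 1,3,5-tris(benzyloxy)-2-(3-methoxyprop-2-yn-1-yl)-4-methylbenzene | COC#CCc1c(OCc2ccccc2)cc(OCc2ccccc2)c(C)c1OCc1ccccc1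
A6 | alternative 3 | 1-[2-ethoxy-4-hydroxy-6-methoxy-5-methyl-3-[(2,4,6-trimethoxy-3-methylphenyl)methyl]phenyl]propan-1-one | CCOc1c(C(=O)CC)c(OC)c(C)c(O)c1Cc1c(OC)cc(OC)c(C)c1OC
A7 | alternative 3 | 2-(tert-butyldimethylsilyloxy)-4-methoxy-3-methyl-1-[(2,4,6-trimethoxy-3-methylphenyl)methyl]cyclohexa-1,3-diene | COC1=C(C)C(O[Si](C)(C)C(C)(C)C)=C(Cc2c(OC)cc(OC)c(C)c2OC)CC1
A8 | alternative 3 | 1-ethoxypent-1-yn-3-one | CCOC#CC(=O)CC
A9 | alternative 3 | 2-methylcyclohexane-1,3-dione | CC1C(=O)CCCC1=O
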